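**Retrosynthetic overview**
1. Target 15 comes from global MOM removal of dihydrochalcone 14, which comes from chemoselective 1,4-reduction of chalcone 13.
2. Chalcone 13 is cut at the Cα–Cβ bond: Claisen–Schmidt aldol condensation of methyl ketone 9 (ring A, chromene fragment) with aldehyde 11 (ring B fragment).
3. Ketone 9 comes from chromene 8. The pyran ring is closed on 3-prenylresacetophenone 4 by propargyl ether Claisen rearrangement and electrocyclisation at C5, the only free ortho position.
4. Compound 4 comes from 2,4-dihydroxyacetophenone 1 by O-(1,1-dimethylpropargyl)ation, semihydrogenation and aromatic Claisen rearrangement to C3.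
5. Ring order: both benzene rings are bought; the 2H-pyran ring is the only ring formed (step 5), before the two fragments are joined.

Assumption: the target SMILES has no stereocentre and the molecule is achiral, so "single enantiomer" is taken to mean the one compound drawn; no stereocentre has to be set.

**Route**

Step 1
Reactants: 1 1-(2,4-dihydroxyphenyl)ethan-1-one
Product: 2 1-{2-hydroxy-4-[(2-methylbut-3-yn-2-yl)oxy]phenyl}ethan-1-one
Conditions: 3-chloro-3-methylbut-1-yne (1.5 equiv), K2CO3 (2 equiv), KI (cat.), CuI (cat.), acetone, reflux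
Reagents that add atoms: 3-chloro-3-methylbut-1-yne, CC(C)(Cl)C#C
Why: Williamson-type O-propargylation goes to the 4-OH because the 2-OH is held in a hydrogen bond to the acetyl group and is much less nucleophilic.

Step 2
Reactants: 2 1-{2-hydroxy-4-[(2-methylbut-3-yn-2-yl)oxy]phenyl}ethan-1-one
Product: 3 1-{2-hydroxy-4-[(2-methylbut-3-en-2-yl)oxy]phenyl}ethan-1-one
Conditions: H2 (1 atm), Pd/CaCO3 poisoned with Pb(OAc)2, quinoline, EtOAc, rt, stopped at 1 equiv H2
Reagents that add atoms: none
Why: Lindlar semihydrogenation stops at the terminal alkene because the poisoned palladium surface binds the alkyne far more strongly than the alkene and does not touch the aryl ketone.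

Step 3
Reactants: 3 1-{2-hydroxy-4-[(2-methylbut-3-en-2-yl)oxy]phenyl}ethan-1-one
Product: 4 1-[2,4-dihydroxy-3-(3-methylbut-2-en-1-yl)phenyl]ethan-1-one
Conditions: PhNEt2, 140 °C, N2
Reagents that add atoms: none
Why: Aromatic Claisen ([3,3]-sigmatropic) rearrangement with allylic inversion turns the 1,1-dimethylallyl ether into a C-prenyl group, directed to C3 because the hydrogen-bonded chelate gives the C3–C4 bond the higher double-bond character, and tautomerisation restores the phenol.

Step 4
Reactants: 4 1-[2,4-dihydroxy-3-(3-methylbut-2-en-1-yl)phenyl]ethan-1-one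
Product: 5 1-{2-hydroxy-3-(3-methylbut-2-en-1-yl)-4-[(2-methylbut-3-yn-2-yl)oxy]phenyl}ethan-1-one
Conditions: 3-chloro-3-methylbut-1-yne (2 equiv), K2CO3 (2 equiv), KI (cat.), CuI (cat.), acetone, reflux
Reagents that add atoms: 3-chloro-3-methylbut-1-yne, CC(C)(Cl)C#C
Why: The same Williamson-type O-propargylation again picks the non-chelated 4-OH, and the copper acetylide pathway tolerates the flanking prenyl group.

Step 5
Reactants: 5 1-{2-hydroxy-3-(3-methylbut-2-en-1-yl)-4-[(2-methylbut-3-yn-2-yl)oxy]phenyl}ethan-1-one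
Product: 8 1-[7-hydroxy-2,2-dimethyl-8-(3-methylbut-2-en-1-yl)-2H-chromen-6-yl]ethan-1-one, via allenylphenol 6 (not isolated), via ortho-quinone methide 7 (not isolated)
Conditions: PhNEt2, 190 °C, N2
Reagents that add atoms: none
Why: The aryl propargyl ether Claisen rearrangement can deliver the allene only to the free ortho position C5 (C3 carries the prenyl group), and a 1,5-hydrogen shift followed by oxa-6π-electrocyclisation closes the 2,2-dimethyl-2H-pyran ring.

Step 6
Reactants: 8 1-[7-hydroxy-2,2-dimethyl-8-(3-methylbut-2-en-1-yl)-2H-chromen-6-yl]ethan-1-one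
Product: 9 1-[7-(methoxymethoxy)-2,2-dimethyl-8-(3-methylbut-2-en-1-yl)-2H-chromen-6-yl]ethan-1-one
Conditions: NaH (1.2 equiv), DMF, 0 °C; then MOMCl (1.3 equiv), 0 °C to rt
Reagents that add atoms: chloromethyl methyl ether (MOMCl), COCCl
Why: Irreversible deprotonation breaks the chelate of the hindered phenol and the phenoxide is O-alkylated by the very reactive α-chloro ether (Williamson ether synthesis), masking the acidic OH for the aldol and copper hydride steps.

Step 7
Reactants: 10 4-hydroxybenzaldehyde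
Product: 11 4-(methoxymethoxy)benzaldehyde
Conditions: MOMCl (1.3 equiv), K2CO3 (2 equiv), acetone, rt
Reagents that add atoms: chloromethyl methyl ether (MOMCl), COCCl
Why: Williamson-type MOM protection removes the phenoxide that would otherwise deactivate the aldehyde toward enolate addition under basic aldol conditions.

Step 8
Reactants: 9 1-[7-(methoxymethoxy)-2,2-dimethyl-8-(3-methylbut-2-en-1-yl)-2H-chromen-6-yl]ethan-1-one; 11 4-(methoxymethoxy)benzaldehyde
Product: 13 (2E)-3-[4-(methoxymethoxy)phenyl]-1-[7-(methoxymethoxy)-2,2-dimethyl-8-(3-methylbut-2-en-1-yl)-2H-chromen-6-yl]prop-2-en-1-one, via aldol adduct 12 (not isolated)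
Conditions: KOH (5 equiv), EtOH/H2O (4:1), rt, 24–48 h
Reagents that add atoms: none
Why: Claisen–Schmidt crossed aldol condensation: the methyl ketone enolate adds to the non-enolisable aldehyde and the β-hydroxy ketone loses water by E1cB to give the thermodynamically favoured E enone, with MOM ethers, prenyl and chromene inert to hydroxide.

Step 9
Reactants: 13 (2E)-3-[4-(methoxymethoxy)phenyl]-1-[7-(methoxymethoxy)-2,2-dimethyl-8-(3-methylbut-2-en-1-yl)-2H-chromen-6-yl]prop-2-en-1-one
Product: 14 3-[4-(methoxymethoxy)phenyl]-1-[7-(methoxymethoxy)-2,2-dimethyl-8-(3-methylbut-2-en-1-yl)-2H-chromen-6-yl]propan-1-one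
Conditions: [(Ph3P)CuH]6 (Stryker's reagent, 0.5 equiv of hexamer), H2O (5 equiv), degassed toluene, rt
Reagents that add atoms: none
Why: Copper hydride conjugate reduction delivers hydride only to the β-carbon of the enone and water protonates the resulting enolate, so the unactivated prenyl alkene, the chromene alkene and the ketone are left untouched.

Step 10
Reactants: 14 3-[4-(methoxymethoxy)phenyl]-1-[7-(methoxymethoxy)-2,2-dimethyl-8-(3-methylbut-2-en-1-yl)-2H-chromen-6-yl]propan-1-one
Product: 15 1-[7-hydroxy-2,2-dimethyl-8-(3-methylbut-2-en-1-yl)-2H-chromen-6-yl]-3-(4-hydroxyphenyl)propan-1-one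
Conditions: HCl (3 M aq), MeOH, 40 °C, monitored and quenched with NaHCO3 at full conversion
Reagents that add atoms: none
Why: Acid-catalysed acetal cleavage (transacetalisation to dimethoxymethane in methanol) frees both phenols under conditions mild enough to spare the prenyl and chromene double bonds, whose aromatic ring is deactivated by the chelated acyl group.

**Compound list**
1 | 1-(2,4-dihydroxyphenyl)ethan-1-one (2,4-dihydroxyacetophenone) | CC(=O)c1ccc(O)cc1O | starting material
2 | 1-{2-hydroxy-4-[(2-methylbut-3-yn-2-yl)oxy]phenyl}ethan-1-one | CC(=O)c1ccc(OC(C)(C)C#C)cc1O | intermediate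
3 | 1-{2-hydroxy-4-[(2-methylbut-3-en-2-yl)oxy]phenyl}ethan-1-one | CC(=O)c1ccc(OC(C)(C)C=C)cc1O | intermediate
4 | 1-[2,4-dihydroxy-3-(3-methylbut-2-en-1-yl)phenyl]ethan-1-one | CC(=O)c1ccc(O)c(CC=C(C)C)c1O | intermediate
5 | 1-{2-hydroxy-3-(3-methylbut-2-en-1-yl)-4-[(2-methylbut-3-yn-2-yl)oxy]phenyl}ethan-1-one | CC(=O)c1ccc(OC(C)(C)C#C)c(CC=C(C)C)c1O | intermediate
6 | 1-[2,4-dihydroxy-5-(3-methylbuta-1,2-dien-1-yl)-3-(3-methylbut-2-en-1-yl)phenyl]ethan-1-one (allenylphenol, formed in the flask in step 5) | CC(=O)c1cc(C=C=C(C)C)c(O)c(CC=C(C)C)c1O | intermediate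
7 | (6Z)-4-acetyl-3-hydroxy-2-(3-methylbut-2-en-1-yl)-6-(3-methylbut-2-en-1-ylidene)cyclohexa-2,4-dien-1-one (ortho-quinone methide, formed in the flask in step 5) | CC(C)=C/C=C1/C=C(C(C)=O)C(O)=C(CC=C(C)C)C1=O | intermediate
8 | 1-[7-hydroxy-2,2-dimethyl-8-(3-methylbut-2-en-1-yl)-2H-chromen-6-yl]ethan-1-one | CC(=O)c1cc2C=CC(C)(C)Oc2c(CC=C(C)C)c1O | intermediate
9 | 1-[7-(methoxymethoxy)-2,2-dimethyl-8-(3-methylbut-2-en-1-yl)-2H-chromen-6-yl]ethan-1-one | CC(=O)c1cc2C=CC(C)(C)Oc2c(CC=C(C)C)c1OCOC | intermediate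
10 | 4-hydroxybenzaldehyde | O=Cc1ccc(O)cc1 | starting material
11 | 4-(methoxymethoxy)benzaldehyde | COCOc1ccc(C=O)cc1 | intermediate
12 | 3-hydroxy-3-[4-(methoxymethoxy)phenyl]-1-[7-(methoxymethoxy)-2,2-dimethyl-8-(3-methylbut-2-en-1-yl)-2H-chromen-6-yl]propan-1-one (racemic aldol adduct, formed in the flask in step 8) | COCOc1ccc(C(O)CC(=O)c2cc3C=CC(C)(C)Oc3c(CC=C(C)C)c2OCOC)cc1 | intermediate
13 | (2E)-3-[4-(methoxymethoxy)phenyl]-1-[7-(methoxymethoxy)-2,2-dimethyl-8-(3-methylbut-2-en-1-yl)-2H-chromen-6-yl]prop-2-en-1-one | COCOc1ccc(/C=C/C(=O)c2cc3C=CC(C)(C)Oc3c(CC=C(C)C)c2OCOC)cc1 | intermediate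
14 | 3-[4-(methoxymethoxy)phenyl]-1-[7-(methoxymethoxy)-2,2-dimethyl-8-(3-methylbut-2-en-1-yl)-2H-chromen-6-yl]propan-1-one | COCOc1ccc(CCC(=O)c2cc3C=CC(C)(C)Oc3c(CC=C(C)C)c2OCOC)cc1 | intermediate
15 | 1-[7-hydroxy-2,2-dimethyl-8-(3-methylbut-2-en-1-yl)-2H-chromen-6-yl]-3-(4-hydroxyphenyl)propan-1-one | CC(C)=CCc1c(O)c(C(=O)CCc2ccc(O)cc2)cc2c1OC(C)(C)C=C2 | target

**Step count**
Total steps: 10. Longest linear sequence: 9 steps (steps 1, 2, 3, 4, 5, 6, 8, 9, 10 from compound 1 to compound 15); step 7 is a one-step side branch.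

**Three steps most likely to fail, each with a fallback**

Step 3 (Claisen rearrangement; risk of C5 prenylation, loss of isoprene or chroman formation). The fallback sets out from 1 and comes back to the route at 4. It replaces the sigmatropic route by charge-controlled C-alkylation: 1 is dissolved in 10% aqueous KOH at 0 °C and treated with prenyl bromide, so that the resorcinolate dianion is alkylated mainly at C3, the carbon activated by both oxygens. Compound 4 is separated from the 5-prenyl, diprenyl and O-prenyl by-products by chromatography; the yield is modest but the material is cheap. It makes no compound beyond those of the list (F0).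

Step 9 (conjugate reduction; risk of incomplete conversion with aged copper hydride or of over-reduction). The fallback sets out from 13 and comes back to the route at 14. It goes through an isolable enol derivative instead of a direct hydride reduction: 1,4-hydrosilylation of 13 with Et3SiH and RhCl(PPh3)3 (cat.) in toluene at 50 °C gives triethyl({(1Z)-3-[4-(methoxymethoxy)phenyl]-1-[7-(methoxymethoxy)-2,2-dimethyl-8-(3-methylbut-2-en-1-yl)-2H-chromen-6-yl]prop-1-en-1-yl}oxy)silane F1. This silyl enol ether is then hydrolysed with K2CO3 in MeOH/H2O at rt to 14. The hindered trisubstituted and chromene alkenes are not hydrosilylated under these conditions.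

Step 10 (acidic MOM removal; risk of acid-induced cyclisation of the prenyl group onto the 7-OH or addition to the chromene alkene). The fallback sets out from 8 (with 10 as second partner) and comes back to the route at 15. It swaps the acid-labile protecting groups for allyl ethers that are removed under neutral conditions. Compound 8 with allyl bromide and K2CO3 in DMF at 60 °C gives 1-[2,2-dimethyl-8-(3-methylbut-2-en-1-yl)-7-(prop-2-en-1-yloxy)-2H-chromen-6-yl]ethan-1-one F2. Compound 10 with allyl bromide and K2CO3 in acetone gives 4-(prop-2-en-1-yloxy)benzaldehyde F3. Condensation of the two with KOH in EtOH/H2O passes through the racemic aldol adduct 3-hydroxy-1-[2,2-dimethyl-8-(3-methylbut-2-en-1-yl)-7-(prop-2-en-1-yloxy)-2H-chromen-6-yl]-3-[4-(prop-2-en-1-yloxy)phenyl]propan-1-one F4, which is not isolated. It gives (2E)-1-[2,2-dimethyl-8-(3-methylbut-2-en-1-yl)-7-(prop-2-en-1-yloxy)-2H-chromen-6-yl]-3-[4-(prop-2-en-1-yloxy)phenyl]prop-2-en-1-one F5. Conjugate reduction with [(Ph3P)CuH]6 and H2O in toluene gives 1-[2,2-dimethyl-8-(3-methylbut-2-en-1-yl)-7-(prop-2-en-1-yloxy)-2H-chromen-6-yl]-3-[4-(prop-2-en-1-yloxy)phenyl]propan-1-one F6. Both allyl ethers are then cleaved with Pd(PPh3)4 (cat.) and morpholine in THF at rt to give 15; the C-prenyl group cannot ionise to an allyl complex and stays intact.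

**Further compounds**
F0 | step 3 | none | none
F1 | step 9 | triethyl({(1Z)-3-[4-(methoxymethoxy)phenyl]-1-[7-(methoxymethoxy)-2,2-dimethyl-8-(3-methylbut-2-en-1-yl)-2H-chromen-6-yl]prop-1-en-1-yl}oxy)silane | COCOc1ccc(C/C=C(\O[Si](CC)(CC)CC)c2cc3C=CC(C)(C)Oc3c(CC=C(C)C)c2OCOC)cc1
F2 | step 10 | 1-[2,2-dimethyl-8-(3-methylbut-2-en-1-yl)-7-(prop-2-en-1-yloxy)-2H-chromen-6-yl]ethan-1-one | CC(=O)c1cc2C=CC(C)(C)Oc2c(CC=C(C)C)c1OCC=C
F3 | step 10 | 4-(prop-2-en-1-yloxy)benzaldehyde | C=CCOc1ccc(C=O)cc1
F4 | step 10 | 3-hydroxy-1-[2,2-dimethyl-8-(3-methylbut-2-en-1-yl)-7-(prop-2-en-1-yloxy)-2H-chromen-6-yl]-3-[4-(prop-2-en-1-yloxy)phenyl]propan-1-one (racemic, not isolated) | C=CCOc1ccc(C(O)CC(=O)c2cc3C=CC(C)(C)Oc3c(CC=C(C)C)c2OCC=C)cc1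
F5 | step 10 | (2E)-1-[2,2-dimethyl-8-(3-methylbut-2-en-1-yl)-7-(prop-2-en-1-yloxy)-2H-chromen-6-yl]-3-[4-(prop-2-en-1-yloxy)phenyl]prop-2-en-1-one | C=CCOc1ccc(/C=C/C(=O)c2cc3C=CC(C)(C)Oc3c(CC=C(C)C)c2OCC=C)cc1
F6 | step 10 | 1-[2,2-dimethyl-8-(3-methylbut-2-en-1-yl)-7-(prop-2-en-1-yloxy)-2H-chromen-6-yl]-3-[4-(prop-2-en-1-yloxy)phenyl]propan-1-one | C=CCOc1ccc(CCC(=O)c2cc3C=CC(C)(C)Oc3c(CC=C(C)C)c2OCC=C)cc1
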